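The readings were generated by integration from invented constants; noise was put on by code.

The ratio of reagent in the second phase to starting material in the flask was 1.20, with more reagent than starting material. Counting one reagent per target, I took starting material as the limiting reagent, and I had to decide whether 8.0 h was long enough or the charge should change.

| flask | starting material | reagent in the second phase | remark | time | volume of the second phase over the first |
|---|---|---|---|---|---|
| summer | 0.40 M | 0.24 M | run made earlier |  |  |
| noon | 0.40 M | 0.96 M | run made earlier |  |  |
| dusk | 0.20 M | 0.48 M | run made earlier |  |  |
| flask | 0.40 M | 0.480 M |  | 8.0 h | 1.0 |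

| run | time / h | target / % | starting material / % |
|---|---|---|---|
| summer | 0.833 | 10 | 29 |
| summer | 1.33 | 11 | 25 |
| summer | 2.00 | 17 | 22 |
| summer | 4.00 | 32 | 18 |
| summer | 6.00 | 43 | 15 |
| summer | 10.0 | 52 | 15 |
| noon | 0.833 | 29 | 18 |
| noon | 1.33 | 48 | 9 |
| noon | 2.00 | 59 | 4 |
| noon | 4.00 | 87 | 0 |
| noon | 6.00 | 98 | 1 |
| noon | 10.0 | 102 | 0 |
| dusk | 0.833 | 22 | 21 |
| dusk | 2.50 | 60 | 8 |
| dusk | 4.00 | 78 | 2 |
| dusk | 6.00 | 93 | 1 |
| dusk | 10.0 | 101 | 0 |

(each reading ± 1.5 percentage points)

* the target standing at 8.0 h, as a percentage of the starting material charged
* the change that raises the amount of target at 8.0 h, in percent of the starting material charged most ("none" if none brings more than 2 percentage points) (elm / oak / none)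
* amount of target at 8.0 h, in percent of the starting material charged, after oak

- in the second phase: reagent in the second phase; everything else is in the first
- charges count per volume of the first phase; a concentration in a rate is the amount of a species over the volume of its own phase; every rate counts per litre of the first phase
- what was read earlier has a scatter of 1.5 percentage points, one standard deviation
- the earlier runs hold the two phases in the same ratio of volumes as the flask asked about

I reckoned with what was left, not what was made. I assumed that each target made meant one reagent gone from the second phase, so each target reading gave an estimate of the fraction left there. Summer at 4.00 h showed that fraction halving in 3.64 h. Noon at 1.33 h, with starting material still standing, showed 4.13 h, though its charge was 4.00 times larger. Their mean, 3.88 h, is my estimate of the half-time of the reagent in the second phase, which I applied to the flask: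

half-times passed: 2.06
left in the second phase: 24.0% of its charge
moved: 0.365 M
target: 91.2% of the starting material charged

That fell short of completion, so I chose oak, which is the noon charge, read at 98% after 6.00 h and 102% after 10.0 h.

The forecast gave 79% (72% to 86%), below my figure. It also chose oak, with 100% (97% to 103%), noting: “Oak is exactly the noon run”.

The flask gave 85.0%. Oak gained 14 percentage points against 8.1 points for elm, reaching 98.9%.

    reagent in the reaction phase ⇌ reagent in the second phase, rate k1*([reagent in the reaction phase] - [reagent in the second phase]/K1) per volume of the first phase (partition coefficient = 1.59, kL = 0.366 /h)
    starting material + reagent in the reaction phase → target (k = 42.1 /M/h)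
    starting material ⇌ dormant form (K = 2.60, k = 2.07 /h)

In the flask, reagent in the reaction phase was made 1.03 times as fast as it was used at 2.29 h, and 1.02 times at 8.00 h. The second phase held 23.3% of its charge at 8.0 h against my 24.0%, but 0.0284 M stood in the reaction phase, equal to 7.10% of the starting material charged, and I had counted it as target. With 0.10 M of starting material, target needs 20.8% of the reagent charge, which the half-time moves in 1.31 h, well inside 8.0 h. Computed, that flask gave 98.6%.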